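**Retrosynthetic overview**
1. Target 26 ⇐ ring A end-game (C-3 inversion by oxidation and bulky-hydride reduction, acetylation, O-19 masked as a silyl ether) ⇐ (13E)-enoate acetonide 18.
2. 18 ⇐ β-keto ester 15 ((Z)-enol phosphate plus Me2CuLi brings in C-16 with retention) ⇐ key C-13–C-14 bond by intermolecular aldol addition of the lithium enolate of methyl acetate 12 to aldehyde 11.
3. 11 ⇐ keto aldehyde 4: C-12 → C-13 homologation (Wittig, hydroboration, oxidation) and ring ketone → 8-methyl-7-ene (kinetic enol triflate, Negishi methylation).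
4. 4 ⇐ andrographolide 1 by acetonide protection and double ozonolysis (C-8=C-17 and C-12=C-13).
5. Rings: no carbocycle is built; the trans-decalin (rings A and B) with C-4, C-5, C-9 and C-10 comes intact from 1; only a temporary 1,3-dioxane is closed (step 1) and opened (step 12).

Assumption: andrographolide (bulk plant product, ≥98 %) is taken as a cheap commercial starting material; labdane numbering is used, C-19 is the axial CH2O group on C-4, and C-4, C-5, C-9, C-10 keep the configuration of 1 in every compound.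

**Route**

Step 1
Reactants: 1 andrographolide
Product: 2 (3R)-3,19-O-isopropylideneandrographolide
Conditions: 2,2-dimethoxypropane, PPTS (cat.), toluene/DMSO 10:1, 80 °C
Reagents that add atoms: 2,2-dimethoxypropane, COC(C)(C)OC
Why: Acid-catalysed transacetalisation (acetonide formation) ties the gauche 3-OH/19-OH 1,3-diol into a six-membered dioxane without touching a stereocentre, leaving free only the C-14 hydroxyl of the side chain that is removed next.

Step 2
Reactants: 2 (3R)-3,19-O-isopropylideneandrographolide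
Product: 4 (3R)-3,19-O-isopropylidene-8-oxo-13,14,15,16,17-pentanorlabdan-12-al, via bis-ozonide 3 (not isolated)
Conditions: O3, CH2Cl2, −78 °C; then PPh3, −78 °C → rt
Reagents that add atoms: ozone, [O-][O+]=O
Why: Ozonolysis with reductive work-up cleaves both C=C bonds, giving the ring ketone at C-8 and the aldehyde at C-12 and excising the butenolide, while C-9 keeps its equatorial, thermodynamically preferred substituent.

Step 3
Reactants: 4 (3R)-3,19-O-isopropylidene-8-oxo-13,14,15,16,17-pentanorlabdan-12-al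
Product: 5 (3R)-3,19-O-isopropylidene-14,15,16,17-tetranorlabd-12-en-8-one
Conditions: Ph3PCH3Br, KN(SiMe3)2, THF, 0 °C; then 4, −78 → 0 °C
Reagents that add atoms: methyltriphenylphosphonium bromide, C[P+](c1ccccc1)(c1ccccc1)c1ccccc1.[Br-]
Why: Wittig methylenation with one equivalent of salt-free ylide at low temperature takes the unhindered aldehyde in preference to the α-branched ring ketone and adds the carbon that becomes C-13.

Step 4
Reactants: 5 (3R)-3,19-O-isopropylidene-14,15,16,17-tetranorlabd-12-en-8-one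
Product: 7 (3R)-3,19-O-isopropylidene-14,15,16,17-tetranorlabda-7,12-dien-8-yl trifluoromethanesulfonate, via potassium enolate 6 (not isolated)
Conditions: KN(SiMe3)2, THF, −78 °C; then PhNTf2, −78 → 0 °C
Reagents that add atoms: N-phenylbis(trifluoromethanesulfonimide), O=S(=O)(N(c1ccccc1)S(=O)(=O)C(F)(F)F)C(F)(F)F
Why: Kinetic deprotonation by the bulky amide occurs at the C-7 methylene and not at the hindered tertiary C-9–H, so enol triflate formation fixes the ring double bond at C-7/C-8 and leaves C-9 untouched.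

Step 5
Reactants: 7 (3R)-3,19-O-isopropylidene-14,15,16,17-tetranorlabda-7,12-dien-8-yl trifluoromethanesulfonate
Product: 8 (3R)-3,19-O-isopropylidene-14,15,16-trinorlabda-7,12-diene
Conditions: MeZnCl, Pd(PPh3)4 (5 mol %), THF, 50 °C
Reagents that add atoms: methylzinc chloride, C[Zn]Cl
Why: Negishi cross-coupling under zerovalent palladium catalysis replaces the triflate by methyl (C-17) without moving the double bond, so the 8-methyl-7-ene is obtained regiospecifically and without acid.

Step 6
Reactants: 8 (3R)-3,19-O-isopropylidene-14,15,16-trinorlabda-7,12-diene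
Product: 10 (3R)-3,19-O-isopropylidene-14,15,16-trinorlabd-7-en-13-ol, via alkylborane 9 (not isolated)
Conditions: 9-BBN, THF, 0 °C → rt; then NaOH, H2O2, H2O, 0 °C → rt
Reagents that add atoms: hydrogen peroxide, OO
Why: Brown hydroboration–oxidation with the bulky dialkylborane is anti-Markovnikov and selective for the monosubstituted terminal alkene over the trisubstituted ring alkene, placing oxygen on C-13.

Step 7
Reactants: 10 (3R)-3,19-O-isopropylidene-14,15,16-trinorlabd-7-en-13-ol
Product: 11 (3R)-3,19-O-isopropylidene-14,15,16-trinorlabd-7-en-13-al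
Conditions: Dess–Martin periodinane, pyridine, CH2Cl2, 0 °C → rt
Reagents that add atoms: none
Why: Dess–Martin oxidation stops cleanly at the aldehyde under buffered conditions that spare the acetonide and the ring alkene.

Step 8
Reactants: 11 (3R)-3,19-O-isopropylidene-14,15,16-trinorlabd-7-en-13-al; 12 methyl acetate
Product: 14 methyl (3R)-13-hydroxy-3,19-O-isopropylidene-16-norlabd-7-en-15-oate (both 13-epimers), via lithium enolate 13 (not isolated)
Conditions: 12, LiN(CHMe2)2, THF, −78 °C; then 11, −78 °C; aq. NH4Cl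
Reagents that add atoms: none
Why: Intermolecular aldol addition of the preformed lithium ester enolate to the unhindered, non-branched aldehyde forms the C-13–C-14 bond; the new carbinol centre forms unselectively and is erased in step 9.

Step 9
Reactants: 14 methyl (3R)-13-hydroxy-3,19-O-isopropylidene-16-norlabd-7-en-15-oate
Product: 15 methyl (3R)-3,19-O-isopropylidene-13-oxo-16-norlabd-7-en-15-oate
Conditions: Dess–Martin periodinane, pyridine, CH2Cl2, rt
Reagents that add atoms: none
Why: Dess–Martin oxidation of the β-hydroxy ester gives the β-keto ester and converges both aldol epimers to one compound.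

Step 10
Reactants: 15 methyl (3R)-3,19-O-isopropylidene-13-oxo-16-norlabd-7-en-15-oate
Product: 17 methyl (3R,13Z)-13-(diethoxyphosphoryloxy)-3,19-O-isopropylidene-16-norlabda-7,13-dien-15-oate, via sodium enolate 16 (not isolated)
Conditions: NaH, Et2O, 0 °C; then ClP(O)(OEt)2, 0 °C
Reagents that add atoms: diethyl chlorophosphate, CCOP(=O)(Cl)OCC
Why: O-phosphorylation of the sodium-chelated enolate in ether (Weiler enol phosphate formation) gives the (Z)-enol phosphate, which fixes the geometry of the future trisubstituted alkene.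

Step 11
Reactants: 17 methyl (3R,13Z)-13-(diethoxyphosphoryloxy)-3,19-O-isopropylidene-16-norlabda-7,13-dien-15-oate
Product: 18 methyl (3R,13E)-3,19-O-isopropylidenedioxylabda-7,13-dien-15-oate
Conditions: Me2CuLi (MeLi, CuI), Et2O, −78 → −45 °C; aq. NH4Cl
Reagents that add atoms: lithium dimethylcuprate, [Li+].C[Cu-]C
Why: Cuprate addition–elimination on the enol phosphate replaces the phosphate by methyl (C-16) with retention, so C-12 and the ester end up trans, which is the (13E)-enoate.

Step 12
Reactants: 18 methyl (3R,13E)-3,19-O-isopropylidenedioxylabda-7,13-dien-15-oate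
Product: 19 methyl (3R,13E)-3,19-dihydroxylabda-7,13-dien-15-oate
Conditions: AcOH/H2O/THF 3:1:1, 40 °C
Reagents that add atoms: none
Why: Mild aqueous acid hydrolysis of the acetonide frees the diol without migrating the trisubstituted ring alkene or touching the conjugated ester.

Step 13
Reactants: 19 methyl (3R,13E)-3,19-dihydroxylabda-7,13-dien-15-oate
Product: 20 methyl (3R,13E)-19-(tert-butyldimethylsilyloxy)-3-hydroxylabda-7,13-dien-15-oate
Conditions: TBSCl, imidazole, CH2Cl2, 0 °C → rt
Reagents that add atoms: tert-butyldimethylsilyl chloride, CC(C)(C)[Si](C)(C)Cl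
Why: Silylation is selective for the primary C-19 hydroxyl over the secondary C-3 hydroxyl next to the quaternary carbon.

Step 14
Reactants: 20 methyl (3R,13E)-19-(tert-butyldimethylsilyloxy)-3-hydroxylabda-7,13-dien-15-oate
Product: 21 methyl (13E)-19-(tert-butyldimethylsilyloxy)-3-oxolabda-7,13-dien-15-oate
Conditions: Dess–Martin periodinane, pyridine, CH2Cl2, rt
Reagents that add atoms: none
Why: Dess–Martin oxidation gives the 3-ketone, which can neither eliminate nor undergo retro-aldol cleavage because C-4 is quaternary and O-19 is capped.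

Step 15
Reactants: 21 methyl (13E)-19-(tert-butyldimethylsilyloxy)-3-oxolabda-7,13-dien-15-oate
Product: 22 methyl (3S,13E)-19-(tert-butyldimethylsilyloxy)-3-hydroxylabda-7,13-dien-15-oate
Conditions: LiBH(sec-Bu)3, THF, −78 °C; then H2O
Reagents that add atoms: none
Why: In this bulky trialkylborohydride reduction the hydride enters along the equatorial trajectory, because axial attack is blocked by the axial hydrogens on C-1 and C-5, giving the axial (3S)-alcohol of the target; the β,β-disubstituted enoate is inert at −78 °C.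

Step 16
Reactants: 22 methyl (3S,13E)-19-(tert-butyldimethylsilyloxy)-3-hydroxylabda-7,13-dien-15-oate
Product: 23 (3S,13E)-19-(tert-butyldimethylsilyloxy)-3-hydroxylabda-7,13-dien-15-oic acid
Conditions: LiOH, THF/MeOH/H2O, 40 °C; then aq. HCl to pH 4, 0 °C
Reagents that add atoms: lithium hydroxide, [Li+].[OH-]
Why: Saponification of the methyl ester before the acetate is introduced removes any later need to tell two esters apart, and the neopentyl silyl ether survives the base.

Step 17
Reactants: 23 (3S,13E)-19-(tert-butyldimethylsilyloxy)-3-hydroxylabda-7,13-dien-15-oic acid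
Product: 25 (3S,13E)-3-acetoxy-19-(tert-butyldimethylsilyloxy)labda-7,13-dien-15-oic acid, via mixed anhydride 24 (not isolated)
Conditions: Ac2O, DMAP, pyridine, 40 °C; then H2O/THF, rt
Reagents that add atoms: acetic anhydride, CC(=O)OC(C)=O
Why: DMAP-catalysed acyl transfer acetylates the hindered axial 3-OH, and the mixed anhydride formed at the carboxyl group is hydrolysed at its acetyl carbonyl on aqueous work-up.

Step 18
Reactants: 25 (3S,13E)-3-acetoxy-19-(tert-butyldimethylsilyloxy)labda-7,13-dien-15-oic acid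
Product: 26 (3S,13E)-3-acetoxy-19-hydroxylabda-7,13-dien-15-oic acid (CNP0129162.1)
Conditions: HF·pyridine, THF/pyridine, 0 °C → rt
Reagents that add atoms: none
Why: Fluoride-mediated desilylation frees O-19, and the trans-diaxial arrangement of the 3-acetoxy group and the C-19 carbinol rules out the cyclic orthoester needed for acetyl migration.

**Compound list**
1 | andrographolide | O[C@@H]1CC[C@]2(C)[C@H](CCC(=C)[C@H]2C/C=C3/C(=O)OC[C@H]3O)[C@]1(C)CO | starting material
2 | (3R)-3,19-O-isopropylideneandrographolide | CC1(C)O[C@@H]2CC[C@]3(C)[C@H](CCC(=C)[C@H]3C/C=C4/C(=O)OC[C@H]4O)[C@]2(C)CO1 | intermediate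
3 | bis-ozonide of 2 (1,2,4-trioxolanes at C-8/C-17 and C-12/C-13, ozonide diastereomers) | CC1(C)O[C@@H]2CC[C@]3(C)[C@H](CCC4(OOCO4)[C@H]3CC5OOC6(O5)C(=O)OC[C@H]6O)[C@]2(C)CO1 | intermediate
4 | (3R)-3,19-O-isopropylidene-8-oxo-13,14,15,16,17-pentanorlabdan-12-al | CC1(C)O[C@@H]2CC[C@]3(C)[C@H](CCC(=O)[C@H]3CC=O)[C@]2(C)CO1 | intermediate
5 | (3R)-3,19-O-isopropylidene-14,15,16,17-tetranorlabd-12-en-8-one | CC1(C)O[C@@H]2CC[C@]3(C)[C@H](CCC(=O)[C@H]3CC=C)[C@]2(C)CO1 | intermediate
6 | potassium 7-en-8-olate of 5 | CC1(C)O[C@@H]2CC[C@]3(C)[C@H](CC=C([O-])[C@H]3CC=C)[C@]2(C)CO1.[K+] | intermediate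
7 | (3R)-3,19-O-isopropylidene-14,15,16,17-tetranorlabda-7,12-dien-8-yl trifluoromethanesulfonate | CC1(C)O[C@@H]2CC[C@]3(C)[C@H](CC=C(OS(=O)(=O)C(F)(F)F)[C@H]3CC=C)[C@]2(C)CO1 | intermediate
8 | (3R)-3,19-O-isopropylidene-14,15,16-trinorlabda-7,12-diene | CC1(C)O[C@@H]2CC[C@]3(C)[C@H](CC=C(C)[C@H]3CC=C)[C@]2(C)CO1 | intermediate
9 | B-(C-13 alkyl)-9-borabicyclo[3.3.1]nonane from 8 | CC1(C)O[C@@H]2CC[C@]3(C)[C@H](CC=C(C)[C@H]3CCCB4C5CCCC4CCC5)[C@]2(C)CO1 | intermediate
10 | (3R)-3,19-O-isopropylidene-14,15,16-trinorlabd-7-en-13-ol | CC1(C)O[C@@H]2CC[C@]3(C)[C@H](CC=C(C)[C@H]3CCCO)[C@]2(C)CO1 | intermediate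
11 | (3R)-3,19-O-isopropylidene-14,15,16-trinorlabd-7-en-13-al | CC1(C)O[C@@H]2CC[C@]3(C)[C@H](CC=C(C)[C@H]3CCC=O)[C@]2(C)CO1 | intermediate
12 | methyl acetate | COC(C)=O | starting material
13 | lithium 1-methoxyethenolate (lithium enolate of 12) | [Li+].[O-]C(=C)OC | intermediate
14 | methyl (3R)-13-hydroxy-3,19-O-isopropylidene-16-norlabd-7-en-15-oate (13-epimers) | CC1(C)O[C@@H]2CC[C@]3(C)[C@H](CC=C(C)[C@H]3CCC(O)CC(=O)OC)[C@]2(C)CO1 | intermediate
15 | methyl (3R)-3,19-O-isopropylidene-13-oxo-16-norlabd-7-en-15-oate | CC1(C)O[C@@H]2CC[C@]3(C)[C@H](CC=C(C)[C@H]3CCC(=O)CC(=O)OC)[C@]2(C)CO1 | intermediate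
16 | sodium (Z)-enolate of 15 | CC1(C)O[C@@H]2CC[C@]3(C)[C@H](CC=C(C)[C@H]3CC/C([O-])=C/C(=O)OC)[C@]2(C)CO1.[Na+] | intermediate
17 | methyl (3R,13Z)-13-(diethoxyphosphoryloxy)-3,19-O-isopropylidene-16-norlabda-7,13-dien-15-oate | CC1(C)O[C@@H]2CC[C@]3(C)[C@H](CC=C(C)[C@H]3CC/C(OP(=O)(OCC)OCC)=C/C(=O)OC)[C@]2(C)CO1 | intermediate
18 | methyl (3R,13E)-3,19-O-isopropylidenedioxylabda-7,13-dien-15-oate | CC1(C)O[C@@H]2CC[C@]3(C)[C@H](CC=C(C)[C@H]3CC/C(C)=C/C(=O)OC)[C@]2(C)CO1 | intermediate
19 | methyl (3R,13E)-3,19-dihydroxylabda-7,13-dien-15-oate | O[C@@H]1CC[C@]2(C)[C@H](CC=C(C)[C@H]2CC/C(C)=C/C(=O)OC)[C@]1(C)CO | intermediate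
20 | methyl (3R,13E)-19-(tert-butyldimethylsilyloxy)-3-hydroxylabda-7,13-dien-15-oate | O[C@@H]1CC[C@]2(C)[C@H](CC=C(C)[C@H]2CC/C(C)=C/C(=O)OC)[C@]1(C)CO[Si](C)(C)C(C)(C)C | intermediate
21 | methyl (13E)-19-(tert-butyldimethylsilyloxy)-3-oxolabda-7,13-dien-15-oate | O=C1CC[C@]2(C)[C@H](CC=C(C)[C@H]2CC/C(C)=C/C(=O)OC)[C@]1(C)CO[Si](C)(C)C(C)(C)C | intermediate
22 | methyl (3S,13E)-19-(tert-butyldimethylsilyloxy)-3-hydroxylabda-7,13-dien-15-oate | O[C@H]1CC[C@]2(C)[C@H](CC=C(C)[C@H]2CC/C(C)=C/C(=O)OC)[C@]1(C)CO[Si](C)(C)C(C)(C)C | intermediate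
23 | (3S,13E)-19-(tert-butyldimethylsilyloxy)-3-hydroxylabda-7,13-dien-15-oic acid | O[C@H]1CC[C@]2(C)[C@H](CC=C(C)[C@H]2CC/C(C)=C/C(=O)O)[C@]1(C)CO[Si](C)(C)C(C)(C)C | intermediate
24 | acetic (3S,13E)-3-acetoxy-19-(tert-butyldimethylsilyloxy)labda-7,13-dien-15-oic anhydride | CC(=O)O[C@H]1CC[C@]2(C)[C@H](CC=C(C)[C@H]2CC/C(C)=C/C(=O)OC(C)=O)[C@]1(C)CO[Si](C)(C)C(C)(C)C | intermediate
25 | (3S,13E)-3-acetoxy-19-(tert-butyldimethylsilyloxy)labda-7,13-dien-15-oic acid | CC(=O)O[C@H]1CC[C@]2(C)[C@H](CC=C(C)[C@H]2CC/C(C)=C/C(=O)O)[C@]1(C)CO[Si](C)(C)C(C)(C)C | intermediate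
26 | (3S,4R,5S,9R,10S,13E)-3-acetoxy-19-hydroxylabda-7,13-dien-15-oic acid (CNP0129162.1) | CC(=O)O[C@H]1CC[C@]2(C)[C@H](CC=C(C)[C@H]2CC/C(C)=C/C(=O)O)[C@]1(C)CO | target

**Totals and risks**
Total step count: 18. Longest linear sequence: 18 steps (1 → 26); methyl acetate 12 enters directly in step 8.

Steps most likely to fail:

- **Step 2 (double ozonolysis).** The electron-poor alkylidene lactone reacts slowly with ozone and the γ-keto aldehyde is sensitive. The fallback sets out from 2 and avoids ozonide chemistry. Both alkenes are dihydroxylated (OsO4 cat., N-methylmorpholine N-oxide, acetone/H2O) to the 8,17,12,13-tetraol F1, which is isolated. Glycol cleavage with NaIO4 in THF/H2O then cuts C-8–C-17 and C-12–C-13, and the route is rejoined at 4.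

- **Step 11 (cuprate methylation of the enol phosphate).** The coupling can be sluggish or lose geometric purity. The fallback sets out from 15, which is converted with Tf2O and aqueous LiOH in toluene (chelated lithium enolate) into the (Z)-enol triflate F2. Palladium-catalysed Negishi cross-coupling of F2 with MeZnCl and Pd(PPh3)4 proceeds with retention and comes back to the route at 18.

- **Step 15 (facial selectivity at C-3).** The axial CH2OSi group on C-4 may erode the preference for equatorial hydride delivery. The fallback sets out from 21 and uses substrate direction instead of reagent bulk. The silyl ether is removed with HF·pyridine to give the 19-hydroxy-3-ketone F3. Evans–Saksena reduction with Me4NBH(OAc)3 in MeCN/AcOH at −20 °C delivers hydride intramolecularly from the boron bound to the axial O-19, on the same face as C-19, giving the (3S)-3,19-diol F4. Selective silylation of the primary hydroxyl (TBSCl, imidazole) returns to the route at 22.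

Further compounds
F1 | step 2 | 8,17,12,13-tetrahydroxy derivative of 2 (diastereomers at C-8, C-12, C-13) | CC1(C)O[C@@H]2CC[C@]3(C)[C@H](CCC(O)(CO)[C@H]3CC(O)C4(O)C(=O)OC[C@H]4O)[C@]2(C)CO1
F2 | step 11 | methyl (3R,13Z)-3,19-O-isopropylidene-13-(trifluoromethylsulfonyloxy)-16-norlabda-7,13-dien-15-oate | CC1(C)O[C@@H]2CC[C@]3(C)[C@H](CC=C(C)[C@H]3CC/C(OS(=O)(=O)C(F)(F)F)=C/C(=O)OC)[C@]2(C)CO1
F3 | step 15 | methyl (13E)-19-hydroxy-3-oxolabda-7,13-dien-15-oate | O=C1CC[C@]2(C)[C@H](CC=C(C)[C@H]2CC/C(C)=C/C(=O)OC)[C@]1(C)CO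
F4 | step 15 | methyl (3S,13E)-3,19-dihydroxylabda-7,13-dien-15-oate | O[C@H]1CC[C@]2(C)[C@H](CC=C(C)[C@H]2CC/C(C)=C/C(=O)OC)[C@]1(C)CO
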